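**Retrosynthetic overview**

1. Ring B of the target carries CO2H at C1, flanked by the diaryl-ether oxygen at C2 and the heptyl chain at C6 (OMe at C4). The C6–heptyl and C1–carboxyl bonds are disconnected together to an aryne across C1–C6, heptylmagnesium bromide and CO2.
2. The aryne comes from an aryl ether with I at C1 and F at C6 by iodine–magnesium exchange and loss of fluoride. The aryloxy oxygen beside the triple bond steers heptyl to C6 and magnesium to C1.
3. The O/I/F pattern is fixed without a regiochemical choice: SNAr of the ring A 4-hydroxyl on symmetrical 1,3-difluoro-5-methoxy-2-nitrobenzene, then NO2 → NH2 → I. This is preferred to electrophilic iodination of the finished diaryl ether, where both electron-rich rings offer several competing positions.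
4. Ring A is 5-heptylresorcinol, carboxylated and carried as tert-butyl ester and MOM ether, both removed by CF3CO2H in the last step.
5. No ring is formed; both benzene rings are purchased. Order: ring A carboxyl, diaryl ether, C–I, the two ring B C–C bonds, deprotection.

Key step: step 8

Remark: 5-heptylresorcinol and 1,3-difluoro-5-methoxy-2-nitrobenzene are assumed to be purchasable. Ring B is numbered as the benzoic acid (C1 carboxyl, C2 aryloxy, C4 methoxy, C6 heptyl).

**Route**

Step 1
Reactants: 1 5-heptylresorcinol
Product: 2 2-heptyl-4,6-dihydroxybenzoic acid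
Conditions: MeOMgOCO2Me (methoxymagnesium methyl carbonate, 2 M in DMF, excess), 120 °C, N2; then cold aq. HCl
Reagents that add atoms: methoxymagnesium methyl carbonate COC(=O)O[Mg]OC
Why: Chelation-controlled ortho-carboxylation of the phenol (Kolbe–Schmitt-type reaction with the magnesium methyl carbonate reagent) should take place at the ring carbon between a hydroxyl and the heptyl group, as is known for 5-alkylresorcinols, the magnesium salicylate chelate holding the carboxyl until the cold acid quench.

Step 2
Reactants: 2 2-heptyl-4,6-dihydroxybenzoic acid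
Product: 3 tert-butyl 2-heptyl-4,6-dihydroxybenzoate
Conditions: O-tert-butyl-N,N'-diisopropylisourea (3 equiv), CH2Cl2, rt
Reagents that add atoms: O-tert-butyl-N,N'-diisopropylisourea CC(C)N=C(OC(C)(C)C)NC(C)C
Why: In this isourea esterification the carboxylic acid protonates the isourea and the carboxylate is O-tert-butylated within the ion pair at room temperature, where the far less acidic phenols should stay unalkylated and the acid has no occasion to decarboxylate.

Step 3
Reactants: 3 tert-butyl 2-heptyl-4,6-dihydroxybenzoate; 4 1,3-difluoro-5-methoxy-2-nitrobenzene (1.2 equiv)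
Product: 5 tert-butyl 4-(3-fluoro-5-methoxy-2-nitrophenoxy)-2-heptyl-6-hydroxybenzoate
Conditions: K2CO3 (1.1 equiv), DMF, 50 °C
Reagents that add atoms: none
Why: Nucleophilic aromatic substitution (SNAr): the 4-hydroxyl, para to the ester and free of the hydrogen bond that ties the 6-hydroxyl to the carbonyl, is the one deprotonated and displaces one of the two equivalent fluorides ortho to the nitro group, so ether oxygen, nitro group and remaining fluorine end up on three consecutive carbons by symmetry.

Step 4
Reactants: 5 tert-butyl 4-(3-fluoro-5-methoxy-2-nitrophenoxy)-2-heptyl-6-hydroxybenzoate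
Product: 6 tert-butyl 4-(3-fluoro-5-methoxy-2-nitrophenoxy)-2-heptyl-6-(methoxymethoxy)benzoate
Conditions: MOMCl, iPr2NEt, CH2Cl2, 0 °C to 40 °C
Reagents that add atoms: chloromethyl methyl ether COCCl
Why: O-alkylation of the remaining hydrogen-bonded phenol by the reactive α-chloro ether under amine base (MOM protection) is mild enough that the phenol does not attack the ortho-fluoronitroarene of another molecule.

Step 5
Reactants: 6 tert-butyl 4-(3-fluoro-5-methoxy-2-nitrophenoxy)-2-heptyl-6-(methoxymethoxy)benzoate
Product: 7 tert-butyl 4-(2-amino-3-fluoro-5-methoxyphenoxy)-2-heptyl-6-(methoxymethoxy)benzoate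
Conditions: H2 (1 atm), 10% Pd/C, EtOAc, rt
Reagents that add atoms: none
Why: Catalytic hydrogenation of the nitroarene to the aniline under neutral conditions should leave the aryl fluoride, the diaryl ether, the MOM ether and the tert-butyl ester untouched.

Step 6
Reactants: 7 tert-butyl 4-(2-amino-3-fluoro-5-methoxyphenoxy)-2-heptyl-6-(methoxymethoxy)benzoate
Product: 9 tert-butyl 4-(3-fluoro-2-iodo-5-methoxyphenoxy)-2-heptyl-6-(methoxymethoxy)benzoate, via arenediazonium tosylate 8 (not isolated)
Conditions: t-BuONO (1.5 equiv), p-TsOH·H2O (1.2 equiv), MeCN, 0 °C; then KI (2.5 equiv), H2O, 0 °C to rt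
Reagents that add atoms: potassium iodide [K+].[I-] (iodine of 9); tert-butyl nitrite CC(C)(C)ON=O (outer nitrogen of 8 only); 4-methylbenzenesulfonic acid Cc1ccc(S(=O)(=O)O)cc1 (counter-ion of 8 only)
Why: Diazotization with an alkyl nitrite and about one equivalent of sulfonic acid gives an arenediazonium tosylate that iodide converts to the aryl iodide without copper (Sandmeyer-type iododediazoniation), placing iodine exactly on the carbon between ether oxygen and fluorine; the acid is consumed as the diazonium counter-ion, so the MOM ether and tert-butyl ester should survive at 0 °C.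

Step 7
Reactants: 10 1-bromoheptane
Product: 11 heptylmagnesium bromide
Conditions: Mg turnings, I2 (cat.), THF, 25–40 °C
Reagents that add atoms: magnesium [Mg]
Why: Oxidative insertion of magnesium into the primary alkyl bromide (Grignard reagent formation) gives the reagent as a titrated THF solution.

Step 8
Reactants: 9 tert-butyl 4-(3-fluoro-2-iodo-5-methoxyphenoxy)-2-heptyl-6-(methoxymethoxy)benzoate; 11 heptylmagnesium bromide (4 equiv); 12 carbon dioxide
Product: 16 2-[4-(tert-butoxycarbonyl)-3-heptyl-5-(methoxymethoxy)phenoxy]-6-heptyl-4-methoxybenzoic acid, via 2-fluoroarylmagnesium bromide 13 (not isolated), via ring B aryne 14 (not isolated), via 6-heptylarylmagnesium bromide 15 (not isolated)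
Conditions: 11 (4 equiv), LiCl, THF, −30 °C, then 25–40 °C; then CO2 (dry gas), −20 °C to rt; cold 0.5 M HCl to pH 3
Reagents that add atoms: none
Why: Iodine–magnesium exchange by the first equivalent of 11 gives 13, which on warming loses MgBrF (fluoride rather than the poorer aryloxide leaving group) to form aryne 14 across C1–C6 of ring B; a second equivalent of 11 adds to it and the resulting ortho-arylmagnesium 15 is carboxylated by CO2, so both the C6–heptyl and C1–CO2H bonds are made in one flask. The closest known reaction type is carbomagnesiation of an aryne generated from an ortho-halogenated arylmagnesium species, with electrophilic trapping of the new aryl Grignard reagent. No ring is closed and no stereocentre is formed. The selectivity needed is regiochemical: the inductively withdrawing aryloxy oxygen at C2 distorts the aryne so that C6 is the more electrophilic terminus and the carbanion is best placed at C1 beside oxygen, hence heptyl at C6 and magnesium at C1; the C4 methoxy group, which by induction would slightly favour the anion at C6, is a weak opposing influence. Chemoselectivity rests on the di-ortho-substituted tert-butyl ester of ring A, which should be too hindered for Grignard addition at these temperatures, on the inert MOM ether, and on the excess of 11, which outcompetes 13 for the aryne.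

Step 9
Reactants: 16 2-[4-(tert-butoxycarbonyl)-3-heptyl-5-(methoxymethoxy)phenoxy]-6-heptyl-4-methoxybenzoic acid
Product: 17 4-(2-carboxy-3-heptyl-5-methoxyphenoxy)-2-heptyl-6-hydroxybenzoic acid (CNP0377121.0)
Conditions: CF3CO2H, CH2Cl2, H2O (2 equiv), 0 °C to rt
Reagents that add atoms: none
Why: Acidolysis cleaves the tert-butyl ester to the acid and 2-methylpropene and hydrolyses the MOM acetal to the phenol, while the methyl ether, the diaryl ether and both carboxyl groups should tolerate short exposure to trifluoroacetic acid at or below room temperature.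

**Compound list**

1 | 5-heptylresorcinol | CCCCCCCc1cc(O)cc(O)c1 | starting material
2 | 2-heptyl-4,6-dihydroxybenzoic acid | CCCCCCCc1cc(O)cc(O)c1C(=O)O | intermediate
3 | tert-butyl 2-heptyl-4,6-dihydroxybenzoate | CCCCCCCc1cc(O)cc(O)c1C(=O)OC(C)(C)C | intermediate
4 | 1,3-difluoro-5-methoxy-2-nitrobenzene | COc1cc(F)c([N+](=O)[O-])c(F)c1 | starting material
5 | tert-butyl 4-(3-fluoro-5-methoxy-2-nitrophenoxy)-2-heptyl-6-hydroxybenzoate | CCCCCCCc1cc(Oc2cc(OC)cc(F)c2[N+](=O)[O-])cc(O)c1C(=O)OC(C)(C)C | intermediate
6 | tert-butyl 4-(3-fluoro-5-methoxy-2-nitrophenoxy)-2-heptyl-6-(methoxymethoxy)benzoate | CCCCCCCc1cc(Oc2cc(OC)cc(F)c2[N+](=O)[O-])cc(OCOC)c1C(=O)OC(C)(C)C | intermediate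
7 | tert-butyl 4-(2-amino-3-fluoro-5-methoxyphenoxy)-2-heptyl-6-(methoxymethoxy)benzoate | CCCCCCCc1cc(Oc2cc(OC)cc(F)c2N)cc(OCOC)c1C(=O)OC(C)(C)C | intermediate
8 | 2-[4-(tert-butoxycarbonyl)-3-heptyl-5-(methoxymethoxy)phenoxy]-6-fluoro-4-methoxybenzenediazonium 4-methylbenzenesulfonate | CCCCCCCc1cc(Oc2cc(OC)cc(F)c2[N+]#N)cc(OCOC)c1C(=O)OC(C)(C)C.Cc1ccc(S(=O)(=O)[O-])cc1 | intermediate
9 | tert-butyl 4-(3-fluoro-2-iodo-5-methoxyphenoxy)-2-heptyl-6-(methoxymethoxy)benzoate | CCCCCCCc1cc(Oc2cc(OC)cc(F)c2I)cc(OCOC)c1C(=O)OC(C)(C)C | intermediate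
10 | 1-bromoheptane | CCCCCCCBr | starting material
11 | heptylmagnesium bromide | CCCCCCC[Mg]Br | intermediate
12 | carbon dioxide | O=C=O | starting material
13 | {2-[4-(tert-butoxycarbonyl)-3-heptyl-5-(methoxymethoxy)phenoxy]-6-fluoro-4-methoxyphenyl}magnesium bromide | CCCCCCCc1cc(Oc2cc(OC)cc(F)c2[Mg]Br)cc(OCOC)c1C(=O)OC(C)(C)C | intermediate
14 | tert-butyl 4-[(2,3-didehydro-5-methoxyphenyl)oxy]-2-heptyl-6-(methoxymethoxy)benzoate (ring B aryne) | CCCCCCCc1cc(OC2=CC(OC)=CC#C2)cc(OCOC)c1C(=O)OC(C)(C)C | intermediate
15 | {2-[4-(tert-butoxycarbonyl)-3-heptyl-5-(methoxymethoxy)phenoxy]-6-heptyl-4-methoxyphenyl}magnesium bromide | CCCCCCCc1cc(Oc2cc(OC)cc(CCCCCCC)c2[Mg]Br)cc(OCOC)c1C(=O)OC(C)(C)C | intermediate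
16 | 2-[4-(tert-butoxycarbonyl)-3-heptyl-5-(methoxymethoxy)phenoxy]-6-heptyl-4-methoxybenzoic acid | CCCCCCCc1cc(Oc2cc(OC)cc(CCCCCCC)c2C(=O)O)cc(OCOC)c1C(=O)OC(C)(C)C | intermediate
17 | 4-(2-carboxy-3-heptyl-5-methoxyphenoxy)-2-heptyl-6-hydroxybenzoic acid | CCCCCCCc1cc(Oc2cc(OC)cc(CCCCCCC)c2C(=O)O)cc(O)c1C(=O)O | target

**Step count**

Total steps: 9. Longest linear sequence: 8 (steps 1–6, 8, 9 from 5-heptylresorcinol); step 7 is a one-step side branch.

**Steps most likely to fail**

Step 8 (key step). Several processes could compete:
- fluoride loss from the arylmagnesium may be slow, leaving the fluoro acid after carboxylation;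
- at the temperature needed for aryne formation the Grignard reagent may begin to attack the ring A ester or displace the MOM-oxy group ortho to it;
- the aryne may be captured by the arylmagnesium instead of the alkyl reagent;
- regiocontrol by the aryloxy group may be incomplete.

Fallback, setting out from 9 and returning at 16: exchange with 1.1 equiv of 11 at −40 °C gives 13, which is carboxylated at that temperature, before fluoride is lost, to 2-[4-(tert-butoxycarbonyl)-3-heptyl-5-(methoxymethoxy)phenoxy]-6-fluoro-4-methoxybenzoic acid F1. The fluoride ortho to the free carboxylate of F1 is then displaced by excess 11 in THF (carboxylate-directed nucleophilic aromatic substitution of an unprotected ortho-fluorobenzoic acid by a Grignard reagent). This is an addition–elimination that involves no aryne, so the heptyl group can only enter where fluorine sat. It gives 16.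

Step 6. Three processes could go wrong:
- the diazonium group strongly activates the neighbouring fluoride towards displacement by water or iodide;
- the aryl radical formed on dediazoniation could cyclize onto ring A (dibenzofuran formation) instead of being iodinated;
- the sulfonic acid could begin to cleave the MOM ether.

Fallback, setting out from 3 and returning at 9: Ullmann etherification of the 4-hydroxyl of 3 with 1-bromo-3-fluoro-5-methoxybenzene (CuI, N,N-dimethylglycine, Cs2CO3, dioxane, 90 °C) gives tert-butyl 4-(3-fluoro-5-methoxyphenoxy)-2-heptyl-6-hydroxybenzoate F2. MOM protection (MOMCl, iPr2NEt) gives tert-butyl 4-(3-fluoro-5-methoxyphenoxy)-2-heptyl-6-(methoxymethoxy)benzoate F3. Electrophilic iodination with N-iodosuccinimide and catalytic CF3CO2H in MeCN, expected mainly para to the methoxy group (the carbon between fluorine and the ether oxygen), gives 9. Regioisomeric iodides, including ring A iodides, would have to be separated, which is why this is not the main route.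

Step 2. tert-Butylation may spill over to the 4-hydroxyl, or the electron-rich dihydroxy acid may decarboxylate during esterification or isolation. Uncertain regiocontrol in the carboxylation of step 1 adds to the same weakness.

Fallback, setting out from 1 and returning at 6; the carboxyl carbon is brought in as a formyl group and oxidized only after both phenols are masked:
- Vilsmeier–Haack formylation of 1 (POCl3, DMF) gives 2-heptyl-4,6-dihydroxybenzaldehyde F4.
- SNAr of its 4-hydroxyl on 4 (K2CO3, DMF) gives 4-(3-fluoro-5-methoxy-2-nitrophenoxy)-2-heptyl-6-hydroxybenzaldehyde F5.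
- MOM protection gives 4-(3-fluoro-5-methoxy-2-nitrophenoxy)-2-heptyl-6-(methoxymethoxy)benzaldehyde F6.
- Pinnick oxidation (NaClO2, NaH2PO4, 2-methyl-2-butene, t-BuOH/H2O) gives 4-(3-fluoro-5-methoxy-2-nitrophenoxy)-2-heptyl-6-(methoxymethoxy)benzoic acid F7.
- F7 has no free phenol and is esterified with O-tert-butyl-N,N'-diisopropylisourea to 6.

**Further compounds**

F1 | step 8 | 2-[4-(tert-butoxycarbonyl)-3-heptyl-5-(methoxymethoxy)phenoxy]-6-fluoro-4-methoxybenzoic acid | CCCCCCCc1cc(Oc2cc(OC)cc(F)c2C(=O)O)cc(OCOC)c1C(=O)OC(C)(C)C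
F2 | step 6 | tert-butyl 4-(3-fluoro-5-methoxyphenoxy)-2-heptyl-6-hydroxybenzoate | CCCCCCCc1cc(Oc2cc(F)cc(OC)c2)cc(O)c1C(=O)OC(C)(C)C
F3 | step 6 | tert-butyl 4-(3-fluoro-5-methoxyphenoxy)-2-heptyl-6-(methoxymethoxy)benzoate | CCCCCCCc1cc(Oc2cc(F)cc(OC)c2)cc(OCOC)c1C(=O)OC(C)(C)C
F4 | step 2 | 2-heptyl-4,6-dihydroxybenzaldehyde | CCCCCCCc1cc(O)cc(O)c1C=O
F5 | step 2 | 4-(3-fluoro-5-methoxy-2-nitrophenoxy)-2-heptyl-6-hydroxybenzaldehyde | CCCCCCCc1cc(Oc2cc(OC)cc(F)c2[N+](=O)[O-])cc(O)c1C=O
F6 | step 2 | 4-(3-fluoro-5-methoxy-2-nitrophenoxy)-2-heptyl-6-(methoxymethoxy)benzaldehyde | CCCCCCCc1cc(Oc2cc(OC)cc(F)c2[N+](=O)[O-])cc(OCOC)c1C=O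
F7 | step 2 | 4-(3-fluoro-5-methoxy-2-nitrophenoxy)-2-heptyl-6-(methoxymethoxy)benzoic acid | CCCCCCCc1cc(Oc2cc(OC)cc(F)c2[N+](=O)[O-])cc(OCOC)c1C(=O)O
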